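# Design of a total synthesis of CNP0137897.2, methyl 3α-angeloyloxy-5α-hydroperoxyeudesma-4(15),11(13)-dien-12-oate

## The problem

The target is a eudesmane: a trans-fused decalin in which ring A (C1–C5, C10) and ring B (C5–C10) share the C5–C10 bond. Ring B carries an axial 10β-methyl group (C14) on a quaternary carbon and an equatorial 7β side chain oxidised to a methyl acrylate. Ring A carries an axial 3α-angelate, an exocyclic C4=C15 alkene and an axial tertiary 5α-hydroperoxide. Of the four stereocentres (C3, C5, C7, C10), only C7 can be bought. C7 must control C10 across ring B (a 1,4-relation), and the axial C10 methyl group can then control the face of hydride delivery at C3 and of oxygen delivery at C5. The C7/C10 relation is the classical difficulty: a vinyl ketone annulation on a 2-methyl-5-isopropenylcyclohexanone brings the new chain in axially, cis to the side chain, and gives the 10-epi series. Three groups do not tolerate rough treatment: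

- the allylic hydroperoxide is lost to phosphines, hydrides, strong base and acid (Hock cleavage);
- the (Z)-angelate isomerises to the tiglate on acyl activation or nucleophilic catalysis;
- the acrylate is a Michael acceptor for enolates, hydrides and organometallic reagents.

The feature that makes the key step possible is that C10 lies α to C5, which can be a ketone carbon in a ring B precursor, and that C1 is attached to C10. In a 2-methylidenecyclohexanone the exocyclic carbon is therefore C1, and conjugate addition of a C2–C3 acetate unit there creates the C5–C10 enolate regiospecifically. C14 can then be put on last, axially. The C4=C5 alkene with its C15 methyl group, which the ring A closure leaves behind, is the latent hydroperoxide.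

## Retrosynthesis

**22 to 21.** The C5–O bond is cut and the alkene returned from C4=C15 to C4=C5, which is the retron of an ene reaction of singlet oxygen. The neighbouring options are substitution by a peroxide nucleophile at tertiary C5, or carrying a protected peroxide through the esterification; both are longer and less certain. The precursor 21 lacks the C5 stereocentre and the most fragile group. The forward step must bring oxygen to the α face of C5 and take the hydrogen from C15.

**21 to 19 and 20.** The alkyl–oxygen bond C3–O is cut with inversion. The neighbouring acyl–oxygen cut would need the axial 3α-alcohol, which hydride reduction of the enone does not give, and an activated derivative of angelic acid 20, which puts the Z geometry at risk. Alcohol 19 is the equatorial 3β-epimer and comes from 1,2-reduction of enone 18. The forward step must be a clean SN2 displacement at an allylic carbon without ionisation or elimination.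

**18 back to 14 through 17, 16 and 15.** No skeletal bond is cut; the oxidation level of the side chain is taken back from the acrylate to the isopropenyl group. The adjustment is placed at the enone stage because only there is the ring alkene electron-poor and the isopropenyl group the sole electron-rich alkene. After reduction of C3 the tetrasubstituted C4=C5 alkene would compete. An acrylate carried from the start would not survive the enolate and Grignard steps. Enone 14 has fifteen carbons, two stereocentres and no sensitive group. The forward sequence asks for an allylic oxidation that takes the methyl group of the isopropenyl unit.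

**14 to 12, 11 and 9.** C4=C5 is cut as an aldol condensation and C3–C4 as the acylation of an ethyl nucleophile. The neighbouring cut, C1–C10 together with C4=C5 (vinyl ketone annulation on the 2-methyl ketone), would form C1–C10 last and set C10 the wrong way. This cut leaves C1–C2–C3 on C10 as a propanoate arm, so only C4 and C15 have to be added. Ring A is opened: 9 is monocyclic and already holds both carbon stereocentres. The forward step needs an acyl group that reacts once with the ethyl nucleophile while the ring ketone is masked; the enol lactone 12 of keto acid 11 does both.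

**9 to 4, 5 and 6.** C1–C2 and C10–C14 are cut. This puts the methyl group on last and lets it enter axially on an enolate whose C1 arm is already in place, which gives the cis relation of C14 to the C7 side chain. The precursors are the enone 4, tert-butyl acetate 5 and iodomethane 6. The forward step needs conjugate rather than carbonyl addition, no equilibration of the enolate, and axial methylation.

**4 to 3, 2 and 1.** The enone is taken back by oxidation level to allylic alcohol 3, by epoxide–allylic alcohol isomerisation to epoxide 2, and by epoxidation to (R)-limonene 1. The methyl carbon of 1 becomes C1, its ring becomes ring B and its stereocentre becomes C7.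

## Roads not taken

**Alternative 1: intramolecular cycloaddition of a silyloxydienyne.** The cut is C3–C4 and C5–C10. In the forward step the acyclic dienyne A2 closes rings A and B at once, on heating or with RhCl(PPh3)3, to the cyclohexa-1,4-diene A1.

- Merits: both rings form in one step. The C4=C5 alkene with C15 and the C3 oxygen arrive together, and the E,E-diene geometry gives the 3α configuration directly. In this respect it is better than the chosen plan, which needs a reduction and an inversion to reach 3α.
- Weak points: the C7 stereocentre of A2 has to be made by asymmetric synthesis. The diene terminus C10 carries its methyl group on the inside, which disfavours the s-cis conformer and invites a 1,5-hydrogen shift. The dienophile is an unactivated internal alkyne. C10 is set only by the conformation of a flexible four-carbon tether. After the cycloaddition the C1=C2 alkene must be reduced beside C4=C5, the ketal removed and the methyl ketone homologated by one carbon to the acrylate.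
- Comparison: the chosen plan has to set against the better ring A pattern of A1 a free C7 stereocentre from limonene, a C10 centre set by a well-understood axial alkylation, and a sequence of classical steps without a multistep acyclic precursor.

**Alternative 2: one-carbon insertion into a hydrindanone.** The cut is C3–C4 and C4–C5. The ring-fusion silyl enol ether A4 is cyclopropanated by the zinc carbenoid from CH3CHI2 and Et2Zn, and the siloxycyclopropane is opened with FeCl3 and then NaOAc to the enone A3, which is identical with 14.

- Merits: the enone regiochemistry is unambiguous, and no Grignard reagent or strongly basic aldol step is needed. The endgame from A3 would be the same as here, so the two plans are equal from that point.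
- Weak points: A4 holds the same C7/C10 pair on a hydrindane, where the cis relation of the angular methyl group to the side chain is no easier to set, and it has no short chiral-pool source. The substituted carbenoid has to distinguish a tetrasubstituted enol ether from the isopropenyl group, and FeCl3 is a Lewis acid and one-electron oxidant in the presence of that alkene.
- Comparison: the road to the common enone is longer. The chosen plan reaches 14 from 9 in three classical steps and takes the C10 configuration from limonene.

**Alternative 3: terpene cyclase.** The cut is C6–C7 and C5–C10. A selinene-type synthase with divalent magnesium folds farnesyl diphosphate A6 through a ten-membered ring into α-selinene A5.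

- Merits: one step builds both rings and sets C5, C7 and C10 in absolute terms. In step count to the carbon skeleton it is better than any chemical route, including the chosen one.
- Weak points: A5 has its ring alkene at C3=C4, a hydrogen at C5 and no oxygen at C3. The alkene would have to be moved to C4=C5 with oxygenation at C3 in the α configuration, and the side-chain oxidation would compete with an electron-rich trisubstituted ring alkene. It also requires an expressed enzyme, a production host and separation of selinene isomers.
- Comparison: the chosen plan has to set against the shorter skeleton assembly an enone (14) in which C3, C4, C5 and C15 already stand at the oxidation levels from which the angelate and the hydroperoxide follow in three steps.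

Key step: step 4

## Route

Remark on the chemistry: 2 and 3 are carried as diastereomer mixtures (epoxide cis/trans, carbinol epimers), since the centres in which they differ are erased in step 3.

Step 1
Reactants: 1 (R)-limonene [(4R)-1-methyl-4-(prop-1-en-2-yl)cyclohex-1-ene]
Product: 2 (4R)-1-methyl-4-(prop-1-en-2-yl)-7-oxabicyclo[4.1.0]heptane (limonene 1,2-oxide, cis/trans mixture)
Conditions: mCPBA (1.0 equiv), CH2Cl2, 0 °C
Reagents that add atoms: mCPBA (3-chloroperoxybenzoic acid), O=C(OO)c1cccc(Cl)c1
Why: Prilezhaev epoxidation; the trisubstituted ring alkene is more nucleophilic than the 1,1-disubstituted isopropenyl alkene, so one equivalent of peracid should epoxidise the ring alkene only, and C4 is not touched.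

Step 2
Reactants: 2 limonene 1,2-oxide
Product: 3 (5R)-2-methylidene-5-(prop-1-en-2-yl)cyclohexan-1-ol (mixture of C1 epimers)
Conditions: LiN(iPr)2 (2.5 equiv), Et2O, 0 °C to reflux; H2O
Reagents that add atoms: none
Why: Base-promoted epoxide to allylic alcohol isomerisation (syn β-elimination through the lithium amide bound to the epoxide oxygen); the amide takes the most accessible β-hydrogen, that of the methyl group, so the alkene becomes exocyclic and the oxygen stays on the secondary carbon; both epoxide isomers lead to alcohols that converge in step 3.

Step 3
Reactants: 3 allylic alcohol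
Product: 4 (5R)-2-methylidene-5-(prop-1-en-2-yl)cyclohexan-1-one
Conditions: activated MnO2 (excess), CH2Cl2, 0 °C to rt; filtered, concentrated cold and used at once
Reagents that add atoms: none
Why: Allylic alcohol oxidation with manganese dioxide under neutral conditions, which should neither move the exocyclic alkene into the ring nor touch the isopropenyl group; the enone is used immediately because α-methylene ketones dimerise by hetero-Diels–Alder reaction on standing.

Step 4
Reactants: 4 (5R)-2-methylidene-5-(prop-1-en-2-yl)cyclohexan-1-one; 5 tert-butyl acetate; 6 iodomethane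
Product: 9 tert-butyl 3-[(1S,4R)-1-methyl-2-oxo-4-(prop-1-en-2-yl)cyclohexyl]propanoate, via lithium 1-tert-butoxyethenolate 7 (not isolated), via ring lithium enolate 8 (not isolated)
Conditions: 5 (1.3 equiv), LiN(iPr)2 (1.3 equiv), THF, −78 °C; 4 added slowly, −78 to 0 °C; then 6 (5 equiv), DMPU, −40 to 0 °C
Reagents that add atoms: tert-butyl acetate (5), CC(=O)OC(C)(C)C; iodomethane (6), CI
Why: LiN(iPr)2 converts 5 into the lithium enolate 7, whose carbon (the future C2) adds to the exocyclic methylene carbon of 4 (the future C1) in a Michael addition; addition to the carbonyl group, should it compete at −78 °C, is reversible on warming because the tertiary aldolate can fragment again while the conjugate adduct cannot, so the mixture is expected to drain into enolate 8. Enolate 8 is the tetrasubstituted C5–C10 enolate, formed regiospecifically; it should not equilibrate to the C5–C6 isomer because the flask holds no acid stronger than the ester α-CH2 group and diisopropylamine. Iodomethane then alkylates C10 (SN2 at carbon, forming C10–C14), with DMPU to loosen the aggregate of this hindered enolate. The closest known reaction type is the tandem conjugate addition and enolate alkylation (three-component coupling) of enones, here with a thermodynamically controlled ester-enolate Michael addition to an α-methylene ketone. No ring closes. The new stereocentre C10 is controlled by C7: iodomethane attacks axially through the chair-like transition state in which the isopropenyl group stays equatorial, which places C14 cis to the side chain (1S,4R). The step needs 1,4- over 1,2-addition (unhindered methylene terminus, reversible carbonyl addition), C- over O-alkylation (lithium enolate, soft iodide) and single alkylation (surplus 7 is consumed by iodomethane faster than it can deprotonate 9); the tert-butyl ester is chosen because 7 does not self-condense on warming and the ester is not acylated by 8.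

Step 5
Reactants: 9 tert-butyl 3-[(1S,4R)-1-methyl-2-oxo-4-(prop-1-en-2-yl)cyclohexyl]propanoate
Product: 11 3-[(1S,4R)-1-methyl-2-oxo-4-(prop-1-en-2-yl)cyclohexyl]propanoic acid, via trimethylsilyl ester 10 (not isolated)
Conditions: TMSOTf, 2,6-lutidine, CH2Cl2, 0 °C to rt; then aq. citric acid
Reagents that add atoms: none
Why: Silyl triflate-mediated tert-butyl ester cleavage (O-silylation, loss of the tert-butyl cation as 2-methylpropene, hydrolysis of silyl ester 10 and of any C5–C6 silyl enol ether on work-up); the medium is buffered by the pyridine base, so the isopropenyl group is not protonated as it would be in trifluoroacetic acid.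

Step 6
Reactants: 11 keto acid
Product: 12 (4aS,7R)-4a-methyl-7-(prop-1-en-2-yl)-3,4,4a,5,6,7-hexahydro-2H-chromen-2-one
Conditions: Ac2O, NaOAc, 120 °C
Reagents that add atoms: none
Why: Enol lactonisation of a δ-keto acid through its mixed anhydride; C10 is quaternary, so the ketone can enolise only towards C6 and a single enol lactone should form, and the acetate-buffered medium leaves the isopropenyl group and both stereocentres alone.

Step 7
Reactants: 12 enol lactone
Product: 14 (4aS,7R)-1,4a-dimethyl-7-(prop-1-en-2-yl)-4,4a,5,6,7,8-hexahydronaphthalen-2(3H)-one (α-cyperone), via 1,5-diketone 13 (not isolated)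
Conditions: EtMgBr (1.05 equiv), Et2O/THF, −78 to −20 °C; H2O; then KOH, MeOH, 65 °C
Reagents that add atoms: ethylmagnesium bromide, CC[Mg]Br
Why: Fujimoto–Belleau reaction: the Grignard reagent adds once to the lactone carbonyl (C3–C4), and collapse of the adduct releases the ring ketone as its magnesium enolate, which is inert to further reagent; after protonation to diketone 13, base-mediated aldol condensation of C4 onto C5 and dehydration closes ring A as the conjugated enone, the bridged ketol from the other enolate being unable to dehydrate. No stereocentre is touched (C10 quaternary, C7 not enolisable).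

Step 8
Reactants: 14 α-cyperone
Product: 15 (4aS,7R)-7-(3-hydroxyprop-1-en-2-yl)-1,4a-dimethyl-4,4a,5,6,7,8-hexahydronaphthalen-2(3H)-one
Conditions: SeO2 (cat.), t-BuOOH, CH2Cl2, rt
Reagents that add atoms: tert-butyl hydroperoxide, CC(C)(C)OO (terminal oxidant; the oxygen is passed on through catalytic selenium dioxide, O=[Se]=O)
Why: Riley allylic oxidation in its catalytic form (ene reaction of SeO2 at the alkene, then 2,3-sigmatropic shift); the isopropenyl group is the only electron-rich alkene because C4=C5 is conjugated with the ketone, and the freely rotating methyl group is better aligned than the C7 methine hydrogen; any aldehyde formed by over-oxidation converges in step 9.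

Step 9
Reactants: 15 allylic alcohol
Product: 16 2-[(2R,4aS)-4a,8-dimethyl-7-oxo-1,2,3,4,4a,5,6,7-octahydronaphthalen-2-yl]prop-2-enal
Conditions: activated MnO2, CH2Cl2, rt
Reagents that add atoms: none
Why: Manganese dioxide oxidation of a primary allylic alcohol to the enal, which stops at the aldehyde and leaves the enone untouched.

Step 10
Reactants: 16 enal
Product: 17 2-[(2R,4aS)-4a,8-dimethyl-7-oxo-1,2,3,4,4a,5,6,7-octahydronaphthalen-2-yl]prop-2-enoic acid
Conditions: NaClO2, NaH2PO4, 2-methylbut-2-ene, t-BuOH/H2O, 0 °C to rt
Reagents that add atoms: sodium chlorite, [Na+].[O-]Cl=O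
Why: Pinnick oxidation; chlorous acid adds to the aldehyde and fragments to the acid, and the alkene scavenger removes hypochlorous acid before it can attack the acrylic or enone double bond.

Step 11
Reactants: 17 acrylic acid; 6 iodomethane
Product: 18 methyl 2-[(2R,4aS)-4a,8-dimethyl-7-oxo-1,2,3,4,4a,5,6,7-octahydronaphthalen-2-yl]prop-2-enoate
Conditions: MeI, K2CO3, DMF, rt
Reagents that add atoms: iodomethane (6), CI
Why: SN2 O-alkylation of the carboxylate; K2CO3 is too weak to enolise the enone, so no C-methylation is expected, and no acid or diazoalkane is needed.

Step 12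
Reactants: 18 keto ester
Product: 19 methyl 2-[(2R,4aS,7S)-7-hydroxy-4a,8-dimethyl-1,2,3,4,4a,5,6,7-octahydronaphthalen-2-yl]prop-2-enoate (3β-alcohol)
Conditions: NaBH4, CeCl3·7H2O, MeOH, −78 to −40 °C
Reagents that add atoms: none
Why: Luche reduction; the cerium-modified borohydride attacks the ketone 1,2 and leaves the acrylate alone at low temperature, and hydride arrives axially on the α face, opposite the axial C10 methyl group, so the new C3 carbinol should be the pseudo-equatorial 3β-epimer.

Step 13
Reactants: 19 3β-alcohol; 20 angelic acid [(2Z)-2-methylbut-2-enoic acid]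
Product: 21 methyl 2-[(2R,4aS,7R)-4a,8-dimethyl-7-{[(2Z)-2-methylbut-2-enoyl]oxy}-1,2,3,4,4a,5,6,7-octahydronaphthalen-2-yl]prop-2-enoate (3α-angelate)
Conditions: PPh3, DIAD, toluene, 0 °C to rt
Reagents that add atoms: angelic acid (20), C/C=C(/C)C(=O)O
Why: Mitsunobu esterification; the carboxylate displaces the oxyphosphonium group at C3 by SN2 with inversion, which gives the axial 3α-ester, and because the acid acts only as a nucleophile and is never activated at its acyl carbon the Z geometry should be kept; SN2′ attack would have to occur at the fully substituted C5.

Step 14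
Reactants: 21 3α-angelate
Product: 22 methyl 2-[(2R,4aS,7R,8aS)-8a-hydroperoxy-4a-methyl-8-methylidene-7-{[(2Z)-2-methylbut-2-enoyl]oxy}decahydronaphthalen-2-yl]prop-2-enoate (CNP0137897.2)
Conditions: O2, hν (visible), tetraphenylporphyrin (cat.), CH2Cl2, −20 °C
Reagents that add atoms: dioxygen, O=O
Why: Schenck ene reaction of singlet oxygen with the tetrasubstituted C4=C5 alkene, the only electron-rich alkene left (acrylate and angelate are electron-poor); oxygen should bond to C5 from the α face, opposite the axial C10 methyl group, and on that face only a C15 hydrogen is aligned for abstraction (C3 carries no α-hydrogen and the 6α-hydrogen is pseudo-equatorial), so the alkene moves to C4=C15 and C5 becomes the 5α-hydroperoxide; the neutral, cold conditions end the route, so the peroxide meets no further reagent.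

## Compound list

1 | (R)-limonene, (4R)-1-methyl-4-(prop-1-en-2-yl)cyclohex-1-ene | CC1=CC[C@@H](CC1)C(C)=C | starting material
2 | (4R)-1-methyl-4-(prop-1-en-2-yl)-7-oxabicyclo[4.1.0]heptane (cis/trans mixture) | CC12CC[C@H](CC1O2)C(C)=C | intermediate
3 | (5R)-2-methylidene-5-(prop-1-en-2-yl)cyclohexan-1-ol (C1 epimers) | C=C1CC[C@@H](C(C)=C)CC1O | intermediate
4 | (5R)-2-methylidene-5-(prop-1-en-2-yl)cyclohexan-1-one | C=C1CC[C@@H](C(C)=C)CC1=O | intermediate
5 | tert-butyl acetate | CC(=O)OC(C)(C)C | starting material
6 | iodomethane | CI | starting material
7 | lithium 1-tert-butoxyethenolate (formed in the flask, not isolated) | C=C([O-])OC(C)(C)C.[Li+] | intermediate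
8 | lithium (5R)-2-[3-(tert-butoxy)-3-oxopropyl]-5-(prop-1-en-2-yl)cyclohex-1-en-1-olate (formed in the flask, not isolated) | CC(C)(C)OC(=O)CCC1=C([O-])C[C@@H](CC1)C(C)=C.[Li+] | intermediate
9 | tert-butyl 3-[(1S,4R)-1-methyl-2-oxo-4-(prop-1-en-2-yl)cyclohexyl]propanoate | CC(C)(C)OC(=O)CC[C@]1(C)CC[C@@H](C(C)=C)CC1=O | intermediate
10 | trimethylsilyl 3-[(1S,4R)-1-methyl-2-oxo-4-(prop-1-en-2-yl)cyclohexyl]propanoate (formed in the flask, not isolated) | C[Si](C)(C)OC(=O)CC[C@]1(C)CC[C@@H](C(C)=C)CC1=O | intermediate
11 | 3-[(1S,4R)-1-methyl-2-oxo-4-(prop-1-en-2-yl)cyclohexyl]propanoic acid | OC(=O)CC[C@]1(C)CC[C@@H](C(C)=C)CC1=O | intermediate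
12 | (4aS,7R)-4a-methyl-7-(prop-1-en-2-yl)-3,4,4a,5,6,7-hexahydro-2H-chromen-2-one | O=C1CC[C@]2(C)CC[C@@H](C(C)=C)C=C2O1 | intermediate
13 | (2S,5R)-2-methyl-2-(3-oxopentyl)-5-(prop-1-en-2-yl)cyclohexan-1-one (formed in the flask, not isolated) | CCC(=O)CC[C@]1(C)CC[C@@H](C(C)=C)CC1=O | intermediate
14 | (4aS,7R)-1,4a-dimethyl-7-(prop-1-en-2-yl)-4,4a,5,6,7,8-hexahydronaphthalen-2(3H)-one (α-cyperone) | CC(=C)[C@@H]1CC[C@@]2(C)CCC(=O)C(C)=C2C1 | intermediate
15 | (4aS,7R)-7-(3-hydroxyprop-1-en-2-yl)-1,4a-dimethyl-4,4a,5,6,7,8-hexahydronaphthalen-2(3H)-one | OCC(=C)[C@@H]1CC[C@@]2(C)CCC(=O)C(C)=C2C1 | intermediate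
16 | 2-[(2R,4aS)-4a,8-dimethyl-7-oxo-1,2,3,4,4a,5,6,7-octahydronaphthalen-2-yl]prop-2-enal | O=CC(=C)[C@@H]1CC[C@@]2(C)CCC(=O)C(C)=C2C1 | intermediate
17 | 2-[(2R,4aS)-4a,8-dimethyl-7-oxo-1,2,3,4,4a,5,6,7-octahydronaphthalen-2-yl]prop-2-enoic acid | OC(=O)C(=C)[C@@H]1CC[C@@]2(C)CCC(=O)C(C)=C2C1 | intermediate
18 | methyl 2-[(2R,4aS)-4a,8-dimethyl-7-oxo-1,2,3,4,4a,5,6,7-octahydronaphthalen-2-yl]prop-2-enoate | COC(=O)C(=C)[C@@H]1CC[C@@]2(C)CCC(=O)C(C)=C2C1 | intermediate
19 | methyl 2-[(2R,4aS,7S)-7-hydroxy-4a,8-dimethyl-1,2,3,4,4a,5,6,7-octahydronaphthalen-2-yl]prop-2-enoate | COC(=O)C(=C)[C@@H]1CC[C@@]2(C)CC[C@H](O)C(C)=C2C1 | intermediate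
20 | angelic acid, (2Z)-2-methylbut-2-enoic acid | C/C=C(/C)C(=O)O | starting material
21 | methyl 2-[(2R,4aS,7R)-4a,8-dimethyl-7-{[(2Z)-2-methylbut-2-enoyl]oxy}-1,2,3,4,4a,5,6,7-octahydronaphthalen-2-yl]prop-2-enoate | COC(=O)C(=C)[C@@H]1CC[C@@]2(C)CC[C@@H](OC(=O)/C(C)=C\C)C(C)=C2C1 | intermediate
22 | methyl 2-[(2R,4aS,7R,8aS)-8a-hydroperoxy-4a-methyl-8-methylidene-7-{[(2Z)-2-methylbut-2-enoyl]oxy}decahydronaphthalen-2-yl]prop-2-enoate (CNP0137897.2) | C=C(C(=O)OC)[C@@H]1CC[C@@]2(C)CC[C@@H](OC(=O)/C(C)=C\C)C(=C)[C@]2(OO)C1 | target

## Step count and least certain steps

Total: 14 steps. Longest linear sequence: 14 steps (1 to 22); compounds 5, 6 and 20 enter directly.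

**Step 4 (key step).** Two processes may fail.

- The enolate 7 may add to the carbonyl group of 4 or remove a proton at C6, and the very reactive methylene ketone may then oligomerise.
- The methylation may show incomplete facial selectivity. Iodomethane is small and the directing isopropenyl group is four atoms away, so attack through the ring-flipped half-chair or a twist-boat can compete with the axial path.

Fallback: from 2, a Meinwald rearrangement with catalytic ZnBr2 in toluene gives dihydrocarvone F1. Condensation with (R)-1-phenylethylamine gives the imine F2. Its secondary enamine tautomer adds to tert-butyl acrylate in an aza-ene-type Michael addition to give the alkylated imine F3. Hydrolysis with aqueous acetic acid returns to the route at 9. This path forms C1–C10 in place of C1–C2 and C10–C14, and the amine auxiliary sets C10 and has to override the preference of the ring.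

**Step 7.** The Grignard reagent may add a second time to the ethyl ketone released from the lactone, or attack may be incomplete, because the two carbonyl groups differ little in reactivity once the lactone has opened. Fallback: from 11, 2,2′-dipyridyl disulfide and PPh3 give the S-pyridin-2-yl thioester F4. EtMgBr at −78 °C performs a chelation-assisted acyl substitution that is faster than addition to either ketone and gives diketone 13, now isolated. KOH in methanol closes it to 14.

**Step 8.** The ene reaction may abstract the C7 methine hydrogen, or oxidation may occur at positions activated by the enone (C2, C6), because the selenium reagent has more than one allylic hydrogen within reach. Fallback: from 14, ene-type chlorination with Ca(OCl)2 and CO2 in CH2Cl2/H2O gives the allyl chloride F5. Displacement with KOAc in DMF gives the allyl acetate F6. Methanolysis with K2CO3 in methanol returns to the route at 15.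

**Step 13.** The allylic oxyphosphonium ion may ionise or eliminate before the weakly acidic, hindered carboxylate attacks, which would cost inversion and material to a diene. Fallback: from 19, a Mitsunobu reaction with the stronger 4-nitrobenzoic acid gives the 3α-(4-nitrobenzoate) F7. Methanolysis with K2CO3 in methanol at 0 °C gives the 3α-alcohol F8. Acylation with the mixed anhydride F9 (from 20, 2,4,6-trichlorobenzoyl chloride and Et3N) in toluene at 80 °C, without a nucleophilic catalyst, returns to the route at 21. Inversion and acylation are thereby separated.

Step 14 is not ranked with these. Attack on the α face offers only one aligned hydrogen, and that hydrogen is on C15, so the selectivity rests on the shielding of the β face by the C10 methyl group.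

## Further compounds

F1 | step 4 | (2RS,5R)-2-methyl-5-(prop-1-en-2-yl)cyclohexan-1-one (dihydrocarvone) | CC1CC[C@@H](C(C)=C)CC1=O
F2 | step 4 | (5R)-2-methyl-N-[(1R)-1-phenylethyl]-5-(prop-1-en-2-yl)cyclohexan-1-imine | CC1CC[C@@H](C(C)=C)CC1=N[C@H](C)c1ccccc1
F3 | step 4 | tert-butyl 3-[(1S,4R)-1-methyl-2-{[(1R)-1-phenylethyl]imino}-4-(prop-1-en-2-yl)cyclohexyl]propanoate | CC(C)(C)OC(=O)CC[C@]1(C)CC[C@@H](C(C)=C)CC1=N[C@H](C)c1ccccc1
F4 | step 7 | S-pyridin-2-yl 3-[(1S,4R)-1-methyl-2-oxo-4-(prop-1-en-2-yl)cyclohexyl]propanethioate | O=C(CC[C@]1(C)CC[C@@H](C(C)=C)CC1=O)Sc1ccccn1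
F5 | step 8 | (4aS,7R)-7-(3-chloroprop-1-en-2-yl)-1,4a-dimethyl-4,4a,5,6,7,8-hexahydronaphthalen-2(3H)-one | ClCC(=C)[C@@H]1CC[C@@]2(C)CCC(=O)C(C)=C2C1
F6 | step 8 | 2-[(2R,4aS)-4a,8-dimethyl-7-oxo-1,2,3,4,4a,5,6,7-octahydronaphthalen-2-yl]prop-2-en-1-yl acetate | CC(=O)OCC(=C)[C@@H]1CC[C@@]2(C)CCC(=O)C(C)=C2C1
F7 | step 13 | methyl 2-[(2R,4aS,7R)-4a,8-dimethyl-7-[(4-nitrobenzoyl)oxy]-1,2,3,4,4a,5,6,7-octahydronaphthalen-2-yl]prop-2-enoate | COC(=O)C(=C)[C@@H]1CC[C@@]2(C)CC[C@@H](OC(=O)c3ccc(cc3)[N+](=O)[O-])C(C)=C2C1
F8 | step 13 | methyl 2-[(2R,4aS,7R)-7-hydroxy-4a,8-dimethyl-1,2,3,4,4a,5,6,7-octahydronaphthalen-2-yl]prop-2-enoate | COC(=O)C(=C)[C@@H]1CC[C@@]2(C)CC[C@@H](O)C(C)=C2C1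
F9 | step 13 | (2Z)-2-methylbut-2-enoic 2,4,6-trichlorobenzoic anhydride | C/C=C(/C)C(=O)OC(=O)c1c(Cl)cc(Cl)cc1Cl
A1 | alternative 1 | (3α)-3-[(tert-butyldimethylsilyl)oxy]-11,11-(ethylenedioxy)-13-noreudesma-1,4-diene | CC1(OCCO1)[C@@H]2CC[C@@]3(C)C=C[C@@H](O[Si](C)(C)C(C)(C)C)C(C)=C3C2
A2 | alternative 1 | tert-butyl(dimethyl){[(1E,3E,7R)-4-methyl-7-(2-methyl-1,3-dioxolan-2-yl)undeca-1,3-dien-9-yn-1-yl]oxy}silane | CC#CC[C@@H](CC/C(C)=C/C=C/O[Si](C)(C)C(C)(C)C)C1(C)OCCO1
A3 | alternative 2 | (4aS,7R)-1,4a-dimethyl-7-(prop-1-en-2-yl)-4,4a,5,6,7,8-hexahydronaphthalen-2(3H)-one (eudesma-4,11-dien-3-one, identical with 14) | CC(=C)[C@@H]1CC[C@@]2(C)CCC(=O)C(C)=C2C1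
A4 | alternative 2 | trimethyl{[(3aS,6R)-3a-methyl-6-(prop-1-en-2-yl)-3,3a,4,5,6,7-hexahydro-2H-inden-1-yl]oxy}silane | CC(=C)[C@@H]1CC[C@@]2(C)CCC(O[Si](C)(C)C)=C2C1
A5 | alternative 3 | α-selinene (eudesma-3,11-diene, 5α-H) | CC(=C)[C@@H]1CC[C@@]2(C)CCC=C(C)[C@@H]2C1
A6 | alternative 3 | (2E,6E)-farnesyl diphosphate | CC(C)=CCC/C(C)=C/CC/C(C)=C/COP(=O)(O)OP(=O)(O)O
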